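**Retrosynthetic overview**

- The target comes from its tris-TBS, mono-(2-trimethylsilylethyl) ether by one buffered fluoride deprotection.
- The dihydrofuran is the only ring made and is formed last, by an oxidative [3+2] union of C3/O4 of O-TBS-bisnoryangonin with the styryl C=C of a protected hispidin. These are the two bonds of the fungal oxidative coupling, in the same order: C–C first, then O–C through a quinone-methide-like benzylic cation. The step is run as an asymmetric carbene transfer from an in situ iodonium ylide.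
- Each styrylpyrone comes from triacetic acid lactone (nature's triketide lactone) and a silylated hydroxybenzaldehyde by vinylogous aldol condensation.
- Ring order: both pyranone rings are bought intact; the dihydrofuran ring is closed in the penultimate step.

**Assumptions:** 4-[(tert-butyldimethylsilyl)oxy]benzaldehyde is bought as a catalogue compound. The enantiomer of the tert-leucine-derived dirhodium catalyst that gives the (2S,3S) series is chosen from the first analytical run; the sense of induction is not predicted from a model.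

**Step 1**
Reactants: 1 4-hydroxy-6-methyl-2H-pyran-2-one (triacetic acid lactone)
Product: 2 6-methyl-4-[2-(trimethylsilyl)ethoxy]-2H-pyran-2-one
Conditions: Me3SiCH2CH2OH (1.2 equiv), PPh3, DIAD, THF, 0 °C → rt
Reagents that add atoms: 2-(trimethylsilyl)ethanol, C[Si](C)(C)CCO
Why: Mitsunobu O-alkylation of the acidic vinylogous acid takes place at O4 and masks this pyranone enol, so that only the other pyranone can later be oxidised; no stereocenter is formed.

**Step 2**
Reactants: 3 3,4-dihydroxybenzaldehyde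
Product: 4 3,4-bis[(tert-butyldimethylsilyl)oxy]benzaldehyde
Conditions: TBSCl (2.4 equiv), imidazole (5 equiv), DMF, rt
Reagents that add atoms: tert-butyldimethylsilyl chloride (TBSCl), CC(C)(C)[Si](C)(C)Cl
Why: Imidazole-promoted silylation of both phenols protects the catechol against oxidation and against the strong base of the next step; no stereocenter is formed.

**Step 3**
Reactants: 2 6-methyl-4-[2-(trimethylsilyl)ethoxy]-2H-pyran-2-one; 4 3,4-bis[(tert-butyldimethylsilyl)oxy]benzaldehyde
Product: 7 6-[(E)-2-{3,4-bis[(tert-butyldimethylsilyl)oxy]phenyl}ethenyl]-4-[2-(trimethylsilyl)ethoxy]-2H-pyran-2-one, via lithium aldolate 5 (not isolated), via mesylate 6 (not isolated)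
Conditions: LiN(iPr)2 (1.1 equiv), THF, −78 °C; 4; MsCl (1.3 equiv), −78 → 0 °C; DBU (2.5 equiv), 0 °C → rt
Reagents that add atoms: none
Why: The lithium amide removes a proton from the vinylogous 6-methyl group, the extended enolate adds to the aldehyde through that carbon (vinylogous aldol addition), and mesylation followed by E1cB elimination gives the conjugated E-alkene under thermodynamic control, so the transient carbinol stereocenter is lost.

**Step 4**
Reactants: 1 4-hydroxy-6-methyl-2H-pyran-2-one; 8 4-[(tert-butyldimethylsilyl)oxy]benzaldehyde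
Product: 10 4-hydroxy-6-[(E)-2-{4-[(tert-butyldimethylsilyl)oxy]phenyl}ethenyl]-2H-pyran-2-one, via aldol adduct 9 (not isolated)
Conditions: LiN(iPr)2 (2.3 equiv), THF, −78 → −40 °C; 8; 1 M HCl quench; then TsOH·H2O (5 mol%), PhMe, 70 °C
Reagents that add atoms: none
Why: The O,C-dianion of the lactone reacts at its more basic methyl-derived carbon (dianion aldol addition), and acid-catalysed E1 dehydration through the p-silyloxybenzylic cation gives the E-styrylpyrone with the 4-hydroxyl left free; no stereocenter remains.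

**Step 5**
Reactants: 10 4-hydroxy-6-[(E)-2-{4-[(tert-butyldimethylsilyl)oxy]phenyl}ethenyl]-2H-pyran-2-one; 7 6-[(E)-2-{3,4-bis[(tert-butyldimethylsilyl)oxy]phenyl}ethenyl]-4-[2-(trimethylsilyl)ethoxy]-2H-pyran-2-one
Product: 12 (2S,3S)-2-{3,4-bis[(tert-butyldimethylsilyl)oxy]phenyl}-6-[(E)-2-{4-[(tert-butyldimethylsilyl)oxy]phenyl}ethenyl]-3-{2-oxo-4-[2-(trimethylsilyl)ethoxy]-2H-pyran-6-yl}-2,3-dihydro-4H-furo[3,2-c]pyran-4-one, via iodonium ylide 11 (not isolated)
Conditions: 10, PhI(OAc)2 (1.0 equiv), MgO (2.5 equiv), 4 Å MS, CH2Cl2, 0 °C, 1 h; suspension added over 8 h to 7 (2.5 equiv), Rh2(NTTL)4 {dirhodium tetrakis[N-(1,8-naphthaloyl)-tert-leucinate]} (2 mol%, antipode giving the (2S,3S) product), CH2Cl2, 23 °C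
Reagents that add atoms: none
Why: Proposed new method: the enol carbon of 10 is oxidised by two electrons to the iodonium ylide 11 (the chemical counterpart of the peroxidase oxidation), the chiral divalent-rhodium carboxylate turns it into an electrophilic carbenoid at C3 that is attacked by the styryl carbon next to the pyranone of 7 on one enantiotopic face (this sets C3 as S inside the pocket of the four naphthaloyl-tert-leucinate ligands), and the resulting p-silyloxybenzylic cation, a masked quinone methide, is captured by the C4 oxygen anti to the new pyranonyl group to give the trans (2S,3S) dihydrofuran; the closest known reaction types are the racemic copper- or rhodium-catalysed dihydrofuran annulation of iodonium ylides of cyclic 1,3-dicarbonyl compounds with styrenes and the enantioselective rhodium-catalysed cyclopropanation of styrenes with in situ iodonium ylides of cyclic malonates.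

**Step 6**
Reactants: 12 (2S,3S)-2-{3,4-bis[(tert-butyldimethylsilyl)oxy]phenyl}-6-[(E)-2-{4-[(tert-butyldimethylsilyl)oxy]phenyl}ethenyl]-3-{2-oxo-4-[2-(trimethylsilyl)ethoxy]-2H-pyran-6-yl}-2,3-dihydro-4H-furo[3,2-c]pyran-4-one
Product: 13 (2S,3S)-2-(3,4-dihydroxyphenyl)-3-(4-hydroxy-2-oxo-2H-pyran-6-yl)-6-[(E)-2-(4-hydroxyphenyl)ethenyl]-2,3-dihydro-4H-furo[3,2-c]pyran-4-one
Conditions: Bu4NF (8 equiv), AcOH (8 equiv), THF, 0 °C → rt, Ar
Reagents that add atoms: none
Why: Fluoride cleaves the three aryl Si–O bonds and triggers the β-elimination of the 2-silylethyl vinylogous ester (fluoride-induced fragmentation releasing ethene), while the acetic acid buffer keeps the phenols protonated so that neither quinone-methide opening of the C2–O bond nor E1cB opening at C3 can scramble the two stereocenters.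

**Compound list**

1 | 4-hydroxy-6-methyl-2H-pyran-2-one (triacetic acid lactone) | Cc1cc(O)cc(=O)o1 | starting material
2 | 6-methyl-4-[2-(trimethylsilyl)ethoxy]-2H-pyran-2-one | Cc1cc(OCC[Si](C)(C)C)cc(=O)o1 | intermediate
3 | 3,4-dihydroxybenzaldehyde | O=Cc1ccc(O)c(O)c1 | starting material
4 | 3,4-bis[(tert-butyldimethylsilyl)oxy]benzaldehyde | O=Cc1ccc(O[Si](C)(C)C(C)(C)C)c(O[Si](C)(C)C(C)(C)C)c1 | intermediate
5 | lithium 1-{3,4-bis[(tert-butyldimethylsilyl)oxy]phenyl}-2-{2-oxo-4-[2-(trimethylsilyl)ethoxy]-2H-pyran-6-yl}ethan-1-olate (racemic, not isolated) | [Li+].[O-]C(Cc1cc(OCC[Si](C)(C)C)cc(=O)o1)c1ccc(O[Si](C)(C)C(C)(C)C)c(O[Si](C)(C)C(C)(C)C)c1 | intermediate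
6 | 1-{3,4-bis[(tert-butyldimethylsilyl)oxy]phenyl}-2-{2-oxo-4-[2-(trimethylsilyl)ethoxy]-2H-pyran-6-yl}ethyl methanesulfonate (racemic, not isolated) | CS(=O)(=O)OC(Cc1cc(OCC[Si](C)(C)C)cc(=O)o1)c1ccc(O[Si](C)(C)C(C)(C)C)c(O[Si](C)(C)C(C)(C)C)c1 | intermediate
7 | 6-[(E)-2-{3,4-bis[(tert-butyldimethylsilyl)oxy]phenyl}ethenyl]-4-[2-(trimethylsilyl)ethoxy]-2H-pyran-2-one | O=c1cc(OCC[Si](C)(C)C)cc(/C=C/c2ccc(O[Si](C)(C)C(C)(C)C)c(O[Si](C)(C)C(C)(C)C)c2)o1 | intermediate
8 | 4-[(tert-butyldimethylsilyl)oxy]benzaldehyde | O=Cc1ccc(O[Si](C)(C)C(C)(C)C)cc1 | starting material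
9 | 4-hydroxy-6-(2-hydroxy-2-{4-[(tert-butyldimethylsilyl)oxy]phenyl}ethyl)-2H-pyran-2-one (racemic, not isolated) | OC(Cc1cc(O)cc(=O)o1)c1ccc(O[Si](C)(C)C(C)(C)C)cc1 | intermediate
10 | 4-hydroxy-6-[(E)-2-{4-[(tert-butyldimethylsilyl)oxy]phenyl}ethenyl]-2H-pyran-2-one | O=c1cc(O)cc(/C=C/c2ccc(O[Si](C)(C)C(C)(C)C)cc2)o1 | intermediate
11 | 6-[(E)-2-{4-[(tert-butyldimethylsilyl)oxy]phenyl}ethenyl]-2-oxo-3-(phenyliodonio)-2H-pyran-4-olate (iodonium ylide, not isolated) | [O-]c1cc(/C=C/c2ccc(O[Si](C)(C)C(C)(C)C)cc2)oc(=O)c1[I+]c1ccccc1 | intermediate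
12 | (2S,3S)-2-{3,4-bis[(tert-butyldimethylsilyl)oxy]phenyl}-6-[(E)-2-{4-[(tert-butyldimethylsilyl)oxy]phenyl}ethenyl]-3-{2-oxo-4-[2-(trimethylsilyl)ethoxy]-2H-pyran-6-yl}-2,3-dihydro-4H-furo[3,2-c]pyran-4-one | O=c1cc(OCC[Si](C)(C)C)cc([C@H]2c3c(cc(/C=C/c4ccc(O[Si](C)(C)C(C)(C)C)cc4)oc3=O)O[C@@H]2c2ccc(O[Si](C)(C)C(C)(C)C)c(O[Si](C)(C)C(C)(C)C)c2)o1 | intermediate
13 | (2S,3S)-2-(3,4-dihydroxyphenyl)-3-(4-hydroxy-2-oxo-2H-pyran-6-yl)-6-[(E)-2-(4-hydroxyphenyl)ethenyl]-2,3-dihydro-4H-furo[3,2-c]pyran-4-one | O=c1cc(O)cc([C@H]2c3c(cc(/C=C/c4ccc(O)cc4)oc3=O)O[C@@H]2c2ccc(O)c(O)c2)o1 | target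

**Totals**

Total step count: 6. Longest linear sequence: 4 (step 1 or step 2, then steps 3, 5 and 6).

**Three steps most likely to fail**

Step 5 is the riskiest step. The trans-disubstituted, pyranone-conjugated alkene of 7 may react slowly with the carbenoid. The carbenoid may also add to the styryl group of a second molecule of 10, which the slow addition and the excess of 7 are meant to suppress. Ring closure through the lactone carbonyl oxygen would give the isomeric furo[2,3-b]pyran-4-one. The level and the sense of enantioselection are untested. The fallback sets out from 7 and 10 and comes back at 12. It is a radical oxidative [3+2] coupling with Mn(OAc)3·2H2O (trivalent manganese, 2.2 equiv) in AcOH at 50 °C, with 7 in threefold excess and 10 added slowly. This gives the racemic trans adduct, that is 12 together with (2R,3R)-2-{3,4-bis[(tert-butyldimethylsilyl)oxy]phenyl}-6-[(E)-2-{4-[(tert-butyldimethylsilyl)oxy]phenyl}ethenyl]-3-{2-oxo-4-[2-(trimethylsilyl)ethoxy]-2H-pyran-6-yl}-2,3-dihydro-4H-furo[3,2-c]pyran-4-one F1. The two are separated by preparative chromatography on an amylose tris(3,5-dimethylphenylcarbamate) stationary phase to return 12.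

Step 3 may suffer from ring metalation of 2 at C3 or C5 instead of the methyl group, or from retro-aldol during the mesylation. The fallback sets out from 2 and comes back at 7 by an olefination instead of an aldol condensation. Wohl–Ziegler bromination (NBS, AIBN, PhCF3, 80 °C) gives 6-(bromomethyl)-4-[2-(trimethylsilyl)ethoxy]-2H-pyran-2-one F2. Michaelis–Arbuzov reaction with P(OEt)3 at 120 °C gives diethyl {2-oxo-4-[2-(trimethylsilyl)ethoxy]-2H-pyran-6-yl}methylphosphonate F3. Horner–Wadsworth–Emmons reaction of F3 with 4 (LiN(SiMe3)2, THF, −78 → 0 °C) gives the E-alkene 7.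

Step 6 may stall at the 2-silylethyl ether under buffered fluoride. If the buffer is left out, the free p-hydroxyphenyl group can open the C2–O bond through a quinone methide and erode the stereocenters. The fallback sets out from 12 and comes back at 13 in two orthogonal stages. TFA in CH2Cl2 at 0 °C removes the 2-silylethyl group by acidolysis while all three phenols are still silylated, so no quinone methide can form. This gives (2S,3S)-2-{3,4-bis[(tert-butyldimethylsilyl)oxy]phenyl}-6-[(E)-2-{4-[(tert-butyldimethylsilyl)oxy]phenyl}ethenyl]-3-(4-hydroxy-2-oxo-2H-pyran-6-yl)-2,3-dihydro-4H-furo[3,2-c]pyran-4-one F4. Et3N·3HF in MeCN at 0 °C → rt then removes the aryl silyl groups under weakly acidic conditions to give 13.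

**Further compounds**

F1 | step 5 | (2R,3R)-2-{3,4-bis[(tert-butyldimethylsilyl)oxy]phenyl}-6-[(E)-2-{4-[(tert-butyldimethylsilyl)oxy]phenyl}ethenyl]-3-{2-oxo-4-[2-(trimethylsilyl)ethoxy]-2H-pyran-6-yl}-2,3-dihydro-4H-furo[3,2-c]pyran-4-one | O=c1cc(OCC[Si](C)(C)C)cc([C@@H]2c3c(cc(/C=C/c4ccc(O[Si](C)(C)C(C)(C)C)cc4)oc3=O)O[C@H]2c2ccc(O[Si](C)(C)C(C)(C)C)c(O[Si](C)(C)C(C)(C)C)c2)o1
F2 | step 3 | 6-(bromomethyl)-4-[2-(trimethylsilyl)ethoxy]-2H-pyran-2-one | BrCc1cc(OCC[Si](C)(C)C)cc(=O)o1
F3 | step 3 | diethyl {2-oxo-4-[2-(trimethylsilyl)ethoxy]-2H-pyran-6-yl}methylphosphonate | CCOP(=O)(OCC)Cc1cc(OCC[Si](C)(C)C)cc(=O)o1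
F4 | step 6 | (2S,3S)-2-{3,4-bis[(tert-butyldimethylsilyl)oxy]phenyl}-6-[(E)-2-{4-[(tert-butyldimethylsilyl)oxy]phenyl}ethenyl]-3-(4-hydroxy-2-oxo-2H-pyran-6-yl)-2,3-dihydro-4H-furo[3,2-c]pyran-4-one | O=c1cc(O)cc([C@H]2c3c(cc(/C=C/c4ccc(O[Si](C)(C)C(C)(C)C)cc4)oc3=O)O[C@@H]2c2ccc(O[Si](C)(C)C(C)(C)C)c(O[Si](C)(C)C(C)(C)C)c2)o1
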